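**Retrosynthetic overview**

1. The target is a (2R,3S)-3-arylflavanone (naringenin unit) bonded through C3 to C8'' of an apigenin 7''-O-sulfate. The strategy rests on the flavone pyranone (ring C''): C4'' is a carbonyl carbon between C4a'' and C3'', and O1'' sits on C8a'', ortho to C4a''.
2. Ring C'' is cut into an ortho-iodophenol on the C3 aryl group, CO and 4-benzyloxyphenylacetylene (bonds C4a''–C4'', C4''–C3'', O1''–C2''). Flavanone C4 is carried through this step as a silylated flavan-4-ol.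
3. The 3-arylflavan goes back to an isoflavone: C3–aryl by Suzuki coupling of a 3-iodochromone, C2–aryl by copper-catalysed conjugate arylation, the 2R series by kinetic resolution (asymmetric transfer hydrogenation), C3 trans by equilibration.
4. Ring order: chromone ring C (enaminone iodocyclisation), saturation of C2–C3, then flavone ring C'' (key step). Sulfation, return of C4 to the ketone and hydrogenolysis of five benzyl ethers finish the route.

Key step: step 14

Assumption: the target is taken as the free hydrogen sulfate as drawn (released from its tetrabutylammonium salt at the end, in practice stored as a salt); the C4 configuration of the flavan-4-ol intermediates is immaterial and the all-trans epimer expected from hydride delivery is drawn; Grignard reagent 12 is bought as a THF solution.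

**Route**

Step 1
Reactants: 1 phloroglucinol
Product: 2 5-(benzyloxy)benzene-1,3-diol
Conditions: BnBr (0.5 equiv), K2CO3, DMF, 0 °C to rt
Reagents that add atoms: benzyl bromide, BrCc1ccccc1
Why: Williamson etherification with the halide as limiting reagent should stop largely at the mono-ether, which is separated from recovered 1 and the higher ethers.

Step 2
Reactants: 2 5-(benzyloxy)benzene-1,3-diol
Product: 3 1-(benzyloxy)-3,5-bis(methoxymethoxy)benzene
Conditions: MOMCl, i-Pr2NEt, CH2Cl2, 0 °C to rt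
Reagents that add atoms: chloromethyl methyl ether, COCCl
Why: O-alkylation of both phenols with the α-chloro ether (MOM protection) installs two metalation-directing groups that later come off under acid.

Step 3
Reactants: 3 1-(benzyloxy)-3,5-bis(methoxymethoxy)benzene
Product: 6 [4-(benzyloxy)-2,6-bis(methoxymethoxy)phenyl]boronic acid, via aryllithium 4 (not isolated), via lithium aryltrimethoxyborate 5 (not isolated)
Conditions: n-BuLi, THF, −20 to 0 °C; B(OMe)3, −78 °C to rt; sat. aq. NH4Cl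
Reagents that add atoms: trimethyl borate, COB(OC)OC; water, O
Why: Directed ortho-metalation should take place at the one position flanked by two MOM ethers, and borate trapping with hydrolysis gives the boronic acid, which is used promptly.

Step 4
Reactants: 7 2',4',6'-trihydroxyacetophenone
Product: 8 1-[2,4-bis(benzyloxy)-6-hydroxyphenyl]ethan-1-one
Conditions: BnBr (2.1 equiv), K2CO3, DMF, rt
Reagents that add atoms: benzyl bromide, BrCc1ccccc1
Why: Williamson etherification; the hydroxyl hydrogen-bonded to the acetyl carbonyl is the least nucleophilic and should stay free.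

Step 5
Reactants: 8 1-[2,4-bis(benzyloxy)-6-hydroxyphenyl]ethan-1-one
Product: 9 (E)-1-[2,4-bis(benzyloxy)-6-hydroxyphenyl]-3-(dimethylamino)prop-2-en-1-one
Conditions: Me2NCH(OMe)2, toluene, 90 °C
Reagents that add atoms: N,N-dimethylformamide dimethyl acetal, COC(OC)N(C)C
Why: Condensation of the methyl ketone with the amide acetal gives the enaminone that carries the future C2 of the chromone.

Step 6
Reactants: 9 enaminone
Product: 10 5,7-bis(benzyloxy)-3-iodo-4H-chromen-4-one
Conditions: I2, CHCl3, rt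
Reagents that add atoms: iodine, II
Why: Iodination of the enaminone α-carbon, 6-endo attack of the phenol on the iminium carbon and loss of dimethylamine close the chromone ring (iodocyclisation of a 2-hydroxyaryl enaminone).

Step 7
Reactants: 10 3-iodochromone; 6 arylboronic acid
Product: 11 5,7-bis(benzyloxy)-3-[4-(benzyloxy)-2,6-bis(methoxymethoxy)phenyl]-4H-chromen-4-one
Conditions: Pd(OAc)2 (5 mol %), SPhos (10 mol %), K3PO4, toluene/H2O, 80 °C
Reagents that add atoms: none
Why: Suzuki–Miyaura coupling; the dialkylbiarylphosphine ligand is suited to 2,6-dialkoxyarylboronic acids, and an excess of 6 offsets protodeboronation.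

Step 8
Reactants: 11 isoflavone; 12 4-(benzyloxy)phenylmagnesium bromide
Product: 14 rac-(2R,3S)-5,7-bis(benzyloxy)-3-[4-(benzyloxy)-2,6-bis(methoxymethoxy)phenyl]-2-[4-(benzyloxy)phenyl]-2,3-dihydro-4H-chromen-4-one (racemic trans ketone), via silyl enol ether 13 (not isolated)
Conditions: CuBr·SMe2 (20 mol %), TMSCl, THF, −78 to −20 °C; then 1 M HCl, THF, 0 °C to rt
Reagents that add atoms: none
Why: Copper-catalysed conjugate addition of the Grignard reagent with chlorosilane trapping forms the C2–aryl bond without facial control (racemate), and acid hydrolysis of the enol ether with enolisation lets C3 settle trans, both aryl groups equatorial.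

Step 9
Reactants: 14 racemic trans ketone
Product: 15 (2R,3S)-5,7-bis(benzyloxy)-3-[4-(benzyloxy)-2,6-bis(methoxymethoxy)phenyl]-2-[4-(benzyloxy)phenyl]-2,3-dihydro-4H-chromen-4-one
Conditions: RuCl(p-cymene)[(R,R)-TsDPEN] (2 mol %), HCO2H/Et3N (5:2), EtOAc, rt, stopped just past half conversion
Reagents that add atoms: none
Why: Noyori-type asymmetric transfer hydrogenation run as a kinetic resolution: with the (R,R) ligand the (2S,3R) ketone should be the matched substrate (hydride anti to the C3 aryl group on the carbonyl face the catalyst prefers) and is reduced, so the (2R,3S) ketone is recovered with its enantiomeric purity rising with conversion, the acidic medium leaving the flavanone ring closed (the (S,S) catalyst would be used if the sense of recognition proved opposite).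

Step 10
Reactants: 15 (2R,3S) ketone
Product: 16 (2R,3S)-5,7-bis(benzyloxy)-3-[4-(benzyloxy)-2,6-dihydroxyphenyl]-2-[4-(benzyloxy)phenyl]-2,3-dihydro-4H-chromen-4-one
Conditions: 3 M HCl, MeOH/THF, 45 °C
Reagents that add atoms: none
Why: Acid-catalysed acetal exchange removes both MOM groups while C4 is still a ketone, the oxidation level at which the benzylic C4–O bond cannot ionise, and any C3 epimer formed by enolisation returns to trans.

Step 11
Reactants: 16 dihydroxyaryl ketone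
Product: 17 (2R,3S)-5,7-bis(benzyloxy)-3-[4-(benzyloxy)-2,6-dihydroxy-3-iodophenyl]-2-[4-(benzyloxy)phenyl]-2,3-dihydro-4H-chromen-4-one
Conditions: NIS (1.0 equiv), MeCN/CH2Cl2, −40 to 0 °C
Reagents that add atoms: N-iodosuccinimide, O=C1CCC(=O)N1I
Why: Electrophilic aromatic iodination should go to the free resorcinol ring, the most electron-rich arene while ring A is deactivated by the conjugated ketone, and its two open positions are equivalent, so a single mono-iodide with iodine between a hydroxyl and the benzyl ether is expected.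

Step 12
Reactants: 17 iodo ketone
Product: 18 5-(benzyloxy)-2-[(2R,3R,4R)-5,7-bis(benzyloxy)-2-[4-(benzyloxy)phenyl]-4-hydroxy-3,4-dihydro-2H-chromen-3-yl]-4-iodobenzene-1,3-diol
Conditions: NaBH4, CeCl3·7H2O, MeOH/THF, −40 to 0 °C
Reagents that add atoms: none
Why: Luche reduction keeps the medium near neutral so that the enolate-mediated ring opening that would racemise C2 is avoided; axial hydride delivery should give the all-equatorial alcohol (the C3 descriptor changes to R by the priority rules only), and the C4 configuration is of no consequence.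

Step 13
Reactants: 18 triol
Product: 20 5-(benzyloxy)-2-[(2R,3S,4R)-5,7-bis(benzyloxy)-2-[4-(benzyloxy)phenyl]-4-[(tert-butyldimethylsilyl)oxy]-3,4-dihydro-2H-chromen-3-yl]-4-iodobenzene-1,3-diol, via tris-silyl ether 19 (not isolated)
Conditions: TBSCl, imidazole, DMAP (cat.), DMF, 50 °C; then MeOH, K2CO3, rt
Reagents that add atoms: tert-butyldimethylsilyl chloride, CC(C)(C)[Si](C)(C)Cl
Why: Exhaustive silylation with the chloride (chosen over the Lewis-acidic triflate, which could ionise the electron-rich benzylic C4–O bond) followed by carbonate methanolysis, which cleaves aryl silyl ethers (phenoxide leaving group) far faster than a hindered secondary alkyl silyl ether, should leave only C4 protected.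

Step 14
Reactants: 20 iodoresorcinol flavan; 21 1-(benzyloxy)-4-ethynylbenzene
Product: 24 5-(benzyloxy)-2-[4-(benzyloxy)phenyl]-8-[(2R,3S,4R)-5,7-bis(benzyloxy)-2-[4-(benzyloxy)phenyl]-4-[(tert-butyldimethylsilyl)oxy]-3,4-dihydro-2H-chromen-3-yl]-7-hydroxy-4H-chromen-4-one, via ynone 22 (not isolated), via enaminone 23 (not isolated)
Conditions: PdCl2(PPh3)2 (5 mol %), CO (10 bar), Et2NH, 90 °C
Reagents that add atoms: carbon monoxide, [C-]#[O+]
Why: Zerovalent palladium, formed in situ from PdCl2(PPh3)2, inserts into the C–I bond of 20, CO insertion gives an aroylpalladium iodide, and coupling with the terminal alkyne 21 releases the ortho-hydroxyaryl ynone 22; the closest known reaction type is the carbonylative annulation of ortho-iodophenols with terminal arylacetylenes in secondary amines, which gives flavones. Diethylamine adds to 22 to give the β-amino enone 23, and the hydroxyl next to the new acyl group attacks the β-carbon and expels the amine, so ring C'' closes in the 6-endo sense (6-endo-dig counted on the ynone) with formation of C4a''–C4'', C4''–C3'' and O1''–C2''. No stereocentre is formed, and C2, C3 and C4 of the flavan are not touched by the basic medium because C4 is a silyl ether and not a ketone. Three selectivities are needed: carbonylative over direct alkyne coupling, which the CO pressure secures; 6-endo over 5-exo closure (flavone, not aurone), which the secondary amine secures by routing the closure through 23; and the 8''-linked over the 6''-linked flavone, which the substrate secures because iodine has a free hydroxyl on one side only, the other neighbour being the benzyl ether. The second hydroxyl of the resorcinol ring is meta to the acyl group, cannot reach the ynone and stays free as the site of the sulfate.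

Step 15
Reactants: 24 7''-hydroxyflavone
Product: 26 tetrabutylammonium 5-(benzyloxy)-2-[4-(benzyloxy)phenyl]-8-[(2R,3S,4R)-5,7-bis(benzyloxy)-2-[4-(benzyloxy)phenyl]-4-[(tert-butyldimethylsilyl)oxy]-3,4-dihydro-2H-chromen-3-yl]-4-oxo-4H-chromen-7-yl sulfate, via pyridinium sulfate 25 (not isolated)
Conditions: SO3·pyridine (5 equiv), pyridine, 50 °C; then aq. Bu4NOH, CH2Cl2 extraction
Reagents that add atoms: sulfur trioxide–pyridine complex, O=S(=O)([O-])[n+]1ccccc1; tetrabutylammonium hydroxide, CCCC[N+](CCCC)(CCCC)CCCC.[OH-]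
Why: O-sulfonation of the only free hydroxyl with the amine–SO3 complex, then cation exchange to the lipophilic tetrabutylammonium salt, which can be extracted and chromatographed.

Step 16
Reactants: 26 silyl ether sulfate
Product: 27 tetrabutylammonium 5-(benzyloxy)-2-[4-(benzyloxy)phenyl]-8-[(2R,3R,4R)-5,7-bis(benzyloxy)-2-[4-(benzyloxy)phenyl]-4-hydroxy-3,4-dihydro-2H-chromen-3-yl]-4-oxo-4H-chromen-7-yl sulfate
Conditions: Bu4NF, AcOH, THF, 0 °C to rt
Reagents that add atoms: none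
Why: Buffered fluoride desilylation frees C4–OH; with the neighbouring phenol now a sulfate, no hydroxyl can close onto C4, and the sulfate monoanion is inert to fluoride.

Step 17
Reactants: 27 flavan-4-ol sulfate
Product: 28 tetrabutylammonium 5-(benzyloxy)-2-[4-(benzyloxy)phenyl]-8-[(2R,3S)-5,7-bis(benzyloxy)-2-[4-(benzyloxy)phenyl]-4-oxo-3,4-dihydro-2H-chromen-3-yl]-4-oxo-4H-chromen-7-yl sulfate
Conditions: Dess–Martin periodinane, pyridine, CH2Cl2, 0 °C to rt
Reagents that add atoms: none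
Why: Dess–Martin oxidation under buffered, non-basic conditions restores the flavanone carbonyl; C3 already has the trans configuration, which is also the thermodynamic one, and C2 is not exposed to base.

Step 18
Reactants: 28 pentabenzyl flavanone–flavone sulfate
Product: 29 8-[(2R,3S)-5,7-dihydroxy-2-(4-hydroxyphenyl)-4-oxo-3,4-dihydro-2H-chromen-3-yl]-5-hydroxy-2-(4-hydroxyphenyl)-4-oxo-4H-chromen-7-yl hydrogen sulfate
Conditions: H2 (1 atm), Pd/C (10 %), THF/MeOH, rt; then HCl (1.0 equiv), MeOH/H2O, 0 °C; Sephadex LH-20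
Reagents that add atoms: none
Why: Hydrogenolysis of the five benzyl ethers, stopped at the calculated uptake so that the flavone C2''=C3'' bond, the flavanone carbonyl and the benzylic C2–O1 bond survive; the aryl sulfate is not reduced, and cold protonation with gel filtration gives the free hydrogen sulfate.

**Compound list**

1 | phloroglucinol | Oc1cc(O)cc(O)c1 | starting material
2 | 5-(benzyloxy)benzene-1,3-diol | Oc1cc(O)cc(OCc2ccccc2)c1 | intermediate
3 | 1-(benzyloxy)-3,5-bis(methoxymethoxy)benzene | COCOc1cc(OCOC)cc(OCc2ccccc2)c1 | intermediate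
4 | [4-(benzyloxy)-2,6-bis(methoxymethoxy)phenyl]lithium (not isolated) | [Li]c1c(OCOC)cc(OCc2ccccc2)cc1OCOC | intermediate
5 | lithium [4-(benzyloxy)-2,6-bis(methoxymethoxy)phenyl]trimethoxyborate (not isolated) | [Li+].CO[B-](OC)(OC)c1c(OCOC)cc(OCc2ccccc2)cc1OCOC | intermediate
6 | [4-(benzyloxy)-2,6-bis(methoxymethoxy)phenyl]boronic acid | OB(O)c1c(OCOC)cc(OCc2ccccc2)cc1OCOC | intermediate
7 | 2',4',6'-trihydroxyacetophenone | CC(=O)c1c(O)cc(O)cc1O | starting material
8 | 1-[2,4-bis(benzyloxy)-6-hydroxyphenyl]ethan-1-one | CC(=O)c1c(O)cc(OCc2ccccc2)cc1OCc1ccccc1 | intermediate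
9 | (E)-1-[2,4-bis(benzyloxy)-6-hydroxyphenyl]-3-(dimethylamino)prop-2-en-1-one | CN(C)/C=C/C(=O)c1c(O)cc(OCc2ccccc2)cc1OCc1ccccc1 | intermediate
10 | 5,7-bis(benzyloxy)-3-iodo-4H-chromen-4-one | O=c1c(I)coc2cc(OCc3ccccc3)cc(OCc3ccccc3)c12 | intermediate
11 | 5,7-bis(benzyloxy)-3-[4-(benzyloxy)-2,6-bis(methoxymethoxy)phenyl]-4H-chromen-4-one | O=c1c(-c2c(OCOC)cc(OCc3ccccc3)cc2OCOC)coc2cc(OCc3ccccc3)cc(OCc3ccccc3)c12 | intermediate
12 | 4-(benzyloxy)phenylmagnesium bromide | Br[Mg]c1ccc(OCc2ccccc2)cc1 | starting material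
13 | racemic 5,7-bis(benzyloxy)-3-[4-(benzyloxy)-2,6-bis(methoxymethoxy)phenyl]-2-[4-(benzyloxy)phenyl]-4-(trimethylsilyloxy)-2H-chromene (not isolated) | C[Si](C)(C)OC1=C(c2c(OCOC)cc(OCc3ccccc3)cc2OCOC)C(c2ccc(OCc3ccccc3)cc2)Oc2cc(OCc3ccccc3)cc(OCc3ccccc3)c12 | intermediate
14 | rac-(2R,3S)-5,7-bis(benzyloxy)-3-[4-(benzyloxy)-2,6-bis(methoxymethoxy)phenyl]-2-[4-(benzyloxy)phenyl]-2,3-dihydro-4H-chromen-4-one (trans; both enantiomers given) | O=C1c2c(OCc3ccccc3)cc(OCc3ccccc3)cc2O[C@@H](c2ccc(OCc3ccccc3)cc2)[C@@H]1c1c(OCOC)cc(OCc2ccccc2)cc1OCOC.O=C1c2c(OCc3ccccc3)cc(OCc3ccccc3)cc2O[C@H](c2ccc(OCc3ccccc3)cc2)[C@H]1c1c(OCOC)cc(OCc2ccccc2)cc1OCOC | intermediate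
15 | (2R,3S)-5,7-bis(benzyloxy)-3-[4-(benzyloxy)-2,6-bis(methoxymethoxy)phenyl]-2-[4-(benzyloxy)phenyl]-2,3-dihydro-4H-chromen-4-one | O=C1c2c(OCc3ccccc3)cc(OCc3ccccc3)cc2O[C@@H](c2ccc(OCc3ccccc3)cc2)[C@@H]1c1c(OCOC)cc(OCc2ccccc2)cc1OCOC | intermediate
16 | (2R,3S)-5,7-bis(benzyloxy)-3-[4-(benzyloxy)-2,6-dihydroxyphenyl]-2-[4-(benzyloxy)phenyl]-2,3-dihydro-4H-chromen-4-one | O=C1c2c(OCc3ccccc3)cc(OCc3ccccc3)cc2O[C@@H](c2ccc(OCc3ccccc3)cc2)[C@@H]1c1c(O)cc(OCc2ccccc2)cc1O | intermediate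
17 | (2R,3S)-5,7-bis(benzyloxy)-3-[4-(benzyloxy)-2,6-dihydroxy-3-iodophenyl]-2-[4-(benzyloxy)phenyl]-2,3-dihydro-4H-chromen-4-one | O=C1c2c(OCc3ccccc3)cc(OCc3ccccc3)cc2O[C@@H](c2ccc(OCc3ccccc3)cc2)[C@@H]1c1c(O)cc(OCc2ccccc2)c(I)c1O | intermediate
18 | 5-(benzyloxy)-2-[(2R,3R,4R)-5,7-bis(benzyloxy)-2-[4-(benzyloxy)phenyl]-4-hydroxy-3,4-dihydro-2H-chromen-3-yl]-4-iodobenzene-1,3-diol | O[C@H]1c2c(OCc3ccccc3)cc(OCc3ccccc3)cc2O[C@@H](c2ccc(OCc3ccccc3)cc2)[C@@H]1c1c(O)cc(OCc2ccccc2)c(I)c1O | intermediate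
19 | tris(tert-butyldimethylsilyl) ether of 18, (2R,3S,4R) (not isolated) | CC(C)(C)[Si](C)(C)O[C@H]1c2c(OCc3ccccc3)cc(OCc3ccccc3)cc2O[C@@H](c2ccc(OCc3ccccc3)cc2)[C@@H]1c1c(O[Si](C)(C)C(C)(C)C)cc(OCc2ccccc2)c(I)c1O[Si](C)(C)C(C)(C)C | intermediate
20 | 5-(benzyloxy)-2-[(2R,3S,4R)-5,7-bis(benzyloxy)-2-[4-(benzyloxy)phenyl]-4-[(tert-butyldimethylsilyl)oxy]-3,4-dihydro-2H-chromen-3-yl]-4-iodobenzene-1,3-diol | CC(C)(C)[Si](C)(C)O[C@H]1c2c(OCc3ccccc3)cc(OCc3ccccc3)cc2O[C@@H](c2ccc(OCc3ccccc3)cc2)[C@@H]1c1c(O)cc(OCc2ccccc2)c(I)c1O | intermediate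
21 | 1-(benzyloxy)-4-ethynylbenzene | C#Cc1ccc(OCc2ccccc2)cc1 | starting material
22 | 1-{6-(benzyloxy)-2,4-dihydroxy-3-[(2R,3S,4R)-5,7-bis(benzyloxy)-2-[4-(benzyloxy)phenyl]-4-[(tert-butyldimethylsilyl)oxy]-3,4-dihydro-2H-chromen-3-yl]phenyl}-3-[4-(benzyloxy)phenyl]prop-2-yn-1-one (not isolated) | CC(C)(C)[Si](C)(C)O[C@H]1c2c(OCc3ccccc3)cc(OCc3ccccc3)cc2O[C@@H](c2ccc(OCc3ccccc3)cc2)[C@@H]1c1c(O)cc(OCc2ccccc2)c(C(=O)C#Cc2ccc(OCc3ccccc3)cc2)c1O | intermediate
23 | 3-(diethylamino)prop-2-en-1-one adduct of 22 with diethylamine (not isolated) | CC(C)(C)[Si](C)(C)O[C@H]1c2c(OCc3ccccc3)cc(OCc3ccccc3)cc2O[C@@H](c2ccc(OCc3ccccc3)cc2)[C@@H]1c1c(O)cc(OCc2ccccc2)c(C(=O)C=C(N(CC)CC)c2ccc(OCc3ccccc3)cc2)c1O | intermediate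
24 | 5-(benzyloxy)-2-[4-(benzyloxy)phenyl]-8-[(2R,3S,4R)-5,7-bis(benzyloxy)-2-[4-(benzyloxy)phenyl]-4-[(tert-butyldimethylsilyl)oxy]-3,4-dihydro-2H-chromen-3-yl]-7-hydroxy-4H-chromen-4-one | CC(C)(C)[Si](C)(C)O[C@H]1c2c(OCc3ccccc3)cc(OCc3ccccc3)cc2O[C@@H](c2ccc(OCc3ccccc3)cc2)[C@@H]1c1c(O)cc(OCc2ccccc2)c2c(=O)cc(-c3ccc(OCc4ccccc4)cc3)oc12 | intermediate
25 | pyridinium 7''-sulfate of 24 (not isolated) | c1cc[nH+]cc1.CC(C)(C)[Si](C)(C)O[C@H]1c2c(OCc3ccccc3)cc(OCc3ccccc3)cc2O[C@@H](c2ccc(OCc3ccccc3)cc2)[C@@H]1c1c(OS(=O)(=O)[O-])cc(OCc2ccccc2)c2c(=O)cc(-c3ccc(OCc4ccccc4)cc3)oc12 | intermediate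
26 | tetrabutylammonium 7''-sulfate of 24, (2R,3S,4R) | CCCC[N+](CCCC)(CCCC)CCCC.CC(C)(C)[Si](C)(C)O[C@H]1c2c(OCc3ccccc3)cc(OCc3ccccc3)cc2O[C@@H](c2ccc(OCc3ccccc3)cc2)[C@@H]1c1c(OS(=O)(=O)[O-])cc(OCc2ccccc2)c2c(=O)cc(-c3ccc(OCc4ccccc4)cc3)oc12 | intermediate
27 | tetrabutylammonium 5-(benzyloxy)-2-[4-(benzyloxy)phenyl]-8-[(2R,3R,4R)-5,7-bis(benzyloxy)-2-[4-(benzyloxy)phenyl]-4-hydroxy-3,4-dihydro-2H-chromen-3-yl]-4-oxo-4H-chromen-7-yl sulfate | CCCC[N+](CCCC)(CCCC)CCCC.O[C@H]1c2c(OCc3ccccc3)cc(OCc3ccccc3)cc2O[C@@H](c2ccc(OCc3ccccc3)cc2)[C@@H]1c1c(OS(=O)(=O)[O-])cc(OCc2ccccc2)c2c(=O)cc(-c3ccc(OCc4ccccc4)cc3)oc12 | intermediate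
28 | tetrabutylammonium 5-(benzyloxy)-2-[4-(benzyloxy)phenyl]-8-[(2R,3S)-5,7-bis(benzyloxy)-2-[4-(benzyloxy)phenyl]-4-oxo-3,4-dihydro-2H-chromen-3-yl]-4-oxo-4H-chromen-7-yl sulfate | CCCC[N+](CCCC)(CCCC)CCCC.O=C1c2c(OCc3ccccc3)cc(OCc3ccccc3)cc2O[C@@H](c2ccc(OCc3ccccc3)cc2)[C@@H]1c1c(OS(=O)(=O)[O-])cc(OCc2ccccc2)c2c(=O)cc(-c3ccc(OCc4ccccc4)cc3)oc12 | intermediate
29 | 8-[(2R,3S)-5,7-dihydroxy-2-(4-hydroxyphenyl)-4-oxo-3,4-dihydro-2H-chromen-3-yl]-5-hydroxy-2-(4-hydroxyphenyl)-4-oxo-4H-chromen-7-yl hydrogen sulfate | O=C1c2c(O)cc(O)cc2O[C@@H](c2ccc(O)cc2)[C@@H]1c1c(OS(=O)(=O)O)cc(O)c2c(=O)cc(-c3ccc(O)cc3)oc12 | target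

**Step count and risks**

Total step count: 18. Longest linear sequence: 15 steps (steps 1–3 or 4–6, then 7–18).

Steps most likely to fail:

Step 14. Oxidative addition into the di-ortho-substituted, electron-rich C–I bond may be slow, so that direct (non-carbonylative) alkyne coupling, capture of the aroylpalladium species by diethylamine or protodeiodination outrun ynone formation. The fallback builds the ynone without palladium and CO. It sets out from 19, which is isolated by leaving out the methanolysis of step 13. Iodine–magnesium exchange (i-PrMgCl·LiCl, THF, −20 °C) and trapping with DMF should give the benzaldehyde F1. Addition of the lithium acetylide of 21 (n-BuLi, THF, −78 °C) gives the propargylic alcohol F2 as a mixture of carbinol epimers, and MnO2 (CH2Cl2, rt) oxidises it to the bis-silylated ynone F3. KF in MeOH/Et2NH then frees the two phenols, so that 22 forms and closes through 23 as in the main route, which is rejoined at 24.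

Step 9. The carbonyl group, flanked by the 5-benzyloxy group and the bulky 3-aryl group, may be reduced too slowly, or the catalyst may discriminate too little between the enantiomers. The fallback is a classical resolution from 14. Luche reduction (NaBH4, CeCl3·7H2O, MeOH/THF) gives the racemic all-trans flavan-4-ol F4. Acylation with (1S)-camphanic chloride (DMAP, Et3N, CH2Cl2) gives the camphanate of the 2R alcohol F5 and the camphanate of the 2S alcohol F6, which are separated by chromatography or crystallisation. Methanolysis of F5 (K2CO3, MeOH/THF) gives the (2R,3R,4R)-alcohol F7, and Dess–Martin oxidation returns to the route at 15.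

Step 8. Shielding of the C2=C3 bond by the perpendicular 2,6-disubstituted aryl group may slow conjugate delivery of the aryl group so that 1,2-addition or unchanged 11 prevails. The fallback rebuilds ring C with both aryl groups in place. It sets out from 11: KOH in aqueous ethanol at reflux opens the pyranone with loss of formate to give the deoxybenzoin F8. Condensation with 4-(benzyloxy)benzaldehyde (piperidine, EtOH, reflux; Knoevenagel condensation, then oxa-Michael closure) gives the trans 2,3-diarylchromanone and comes back to the route at 14.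

Further compounds
F1 | step 14 | 6-(benzyloxy)-2,4-bis[(tert-butyldimethylsilyl)oxy]-3-[(2R,3S,4R)-5,7-bis(benzyloxy)-2-[4-(benzyloxy)phenyl]-4-[(tert-butyldimethylsilyl)oxy]-3,4-dihydro-2H-chromen-3-yl]benzaldehyde | CC(C)(C)[Si](C)(C)O[C@H]1c2c(OCc3ccccc3)cc(OCc3ccccc3)cc2O[C@@H](c2ccc(OCc3ccccc3)cc2)[C@@H]1c1c(O[Si](C)(C)C(C)(C)C)cc(OCc2ccccc2)c(C=O)c1O[Si](C)(C)C(C)(C)C
F2 | step 14 | propargylic alcohol from F1 and the acetylide of 21 (carbinol epimers) | CC(C)(C)[Si](C)(C)O[C@H]1c2c(OCc3ccccc3)cc(OCc3ccccc3)cc2O[C@@H](c2ccc(OCc3ccccc3)cc2)[C@@H]1c1c(O[Si](C)(C)C(C)(C)C)cc(OCc2ccccc2)c(C(O)C#Cc2ccc(OCc3ccccc3)cc2)c1O[Si](C)(C)C(C)(C)C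
F3 | step 14 | bis(tert-butyldimethylsilyl) ether of ynone 22 | CC(C)(C)[Si](C)(C)O[C@H]1c2c(OCc3ccccc3)cc(OCc3ccccc3)cc2O[C@@H](c2ccc(OCc3ccccc3)cc2)[C@@H]1c1c(O[Si](C)(C)C(C)(C)C)cc(OCc2ccccc2)c(C(=O)C#Cc2ccc(OCc3ccccc3)cc2)c1O[Si](C)(C)C(C)(C)C
F4 | step 9 | rac-(2R,3R,4R)-5,7-bis(benzyloxy)-3-[4-(benzyloxy)-2,6-bis(methoxymethoxy)phenyl]-2-[4-(benzyloxy)phenyl]-3,4-dihydro-2H-chromen-4-ol (both enantiomers given) | O[C@H]1c2c(OCc3ccccc3)cc(OCc3ccccc3)cc2O[C@@H](c2ccc(OCc3ccccc3)cc2)[C@@H]1c1c(OCOC)cc(OCc2ccccc2)cc1OCOC.O[C@@H]1c2c(OCc3ccccc3)cc(OCc3ccccc3)cc2O[C@H](c2ccc(OCc3ccccc3)cc2)[C@H]1c1c(OCOC)cc(OCc2ccccc2)cc1OCOC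
F5 | step 9 | (1S,4R)-camphanate of the 2R alcohol F7 | O=C(O[C@H]1c2c(OCc3ccccc3)cc(OCc3ccccc3)cc2O[C@@H](c2ccc(OCc3ccccc3)cc2)[C@@H]1c1c(OCOC)cc(OCc2ccccc2)cc1OCOC)[C@@]56CC[C@@](C)(C(=O)O5)C6(C)C
F6 | step 9 | (1S,4R)-camphanate of the enantiomeric 2S alcohol | O=C(O[C@@H]1c2c(OCc3ccccc3)cc(OCc3ccccc3)cc2O[C@H](c2ccc(OCc3ccccc3)cc2)[C@H]1c1c(OCOC)cc(OCc2ccccc2)cc1OCOC)[C@@]56CC[C@@](C)(C(=O)O5)C6(C)C
F7 | step 9 | (2R,3R,4R)-5,7-bis(benzyloxy)-3-[4-(benzyloxy)-2,6-bis(methoxymethoxy)phenyl]-2-[4-(benzyloxy)phenyl]-3,4-dihydro-2H-chromen-4-ol | O[C@H]1c2c(OCc3ccccc3)cc(OCc3ccccc3)cc2O[C@@H](c2ccc(OCc3ccccc3)cc2)[C@@H]1c1c(OCOC)cc(OCc2ccccc2)cc1OCOC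
F8 | step 8 | 1-[2,4-bis(benzyloxy)-6-hydroxyphenyl]-2-[4-(benzyloxy)-2,6-bis(methoxymethoxy)phenyl]ethan-1-one | O=C(Cc1c(OCOC)cc(OCc2ccccc2)cc1OCOC)c1c(O)cc(OCc2ccccc2)cc1OCc1ccccc1
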